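**Plan**

1. The α‑methylene‑γ‑butyrolactone ring (O1–C2(=O)–C3(=CH2)–C3a–C11a), fused at C3a–C11a to the ten‑membered carbocycle, is read as CO2 (C2) + a terminal allene (C3a=C3=CH2) + an aldehyde (C11a=O). One cut removes C2–C3 and C3a–C11a (and O1–C2) and leaves an open‑chain allenyl aldehyde.
2. Further back: the C4 isovalerate and C5 hydroxyl become MOM and TBS ethers; the allene comes from a C3a aldehyde (alkyne, then one‑carbon homologation); the C6 ester from an alkenylstannane and that from the C6≡C7 alkyne; the C4–C5 bond is cut to an ynal and a γ‑alkoxyallylborane; C7–C11a with the C10 methyl come from (S)‑citronellal.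
3. Forward: the chain is built linearly from the citronellal end, the ten‑membered carbocycle and the lactone arise together at the end, and three steps then exchange the protecting groups.
4. Stereochemistry: C10 from (S)‑citronellal; C5 and C4 together from a reagent‑controlled (Z)‑alkoxyallylboration (syn); the C6=C7 geometry from syn‑hydrostannation and stereoretentive carbonylation; C3a by 1,2‑induction from C4 and C11a by the ring closure (anti addition, trans lactone) in the key step.

Key step: step 14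

Remark: locants are those of cyclodeca[b]furan (O1, C2 lactone carbonyl, C3 with its methylidene, C3a, C4 O‑acyl, C5 OH, C6 CO2Me, C7, C8, C9, C10 methyl, C11, C11a O–CH) and are used for all intermediates; the acid work‑up of step 14 is counted as part of that operation.

**Route**

Step 1
Reactants: 1 (S)-citronellal
Product: 2 (6S)-8,8-dimethoxy-2,6-dimethyloct-2-ene
Conditions: HC(OMe)3, MeOH, PPTS (cat.), rt
Reagents that add atoms: trimethyl orthoformate, COC(OC)OC; methanol, CO
Why: Acid‑catalysed acetalization with the orthoformate as water scavenger masks the future C11a aldehyde, the mild acid should avoid the carbonyl‑ene cyclization of citronellal, and the C10 stereocenter is not touched.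

Step 2
Reactants: 2 (6S)-8,8-dimethoxy-2,6-dimethyloct-2-ene
Product: 4 (4S)-6,6-dimethoxy-4-methylhexanal, via ozonide 3 (not isolated)
Conditions: O3, CH2Cl2, −78 °C; then PPh3, −78 °C to rt
Reagents that add atoms: ozone, [O-][O+]=O
Why: Ozonolysis with reductive work‑up cleaves the only C=C bond and gives the C7 aldehyde while the acetal is inert.

Step 3
Reactants: 4 (4S)-6,6-dimethoxy-4-methylhexanal
Product: 5 (5S)-7,7-dimethoxy-5-methylhept-1-yne
Conditions: MeC(O)C(N2)P(O)(OMe)2, K2CO3, MeOH, 0 °C to rt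
Reagents that add atoms: dimethyl (1-diazo-2-oxopropyl)phosphonate, COP(=O)(OC)C(=[N+]=[N-])C(C)=O
Why: The Ohira–Bestmann homologation converts the aldehyde into the terminal alkyne under mild carbonate conditions and adds the future C6.

Step 4
Reactants: 5 (5S)-7,7-dimethoxy-5-methylhept-1-yne
Product: 7 (6S)-8,8-dimethoxy-6-methyloct-2-ynal, via lithium acetylide 6 (not isolated)
Conditions: n-BuLi, THF, −78 °C; DMF, −78 to 0 °C; inverse quench into cold aq. KH2PO4
Reagents that add atoms: N,N-dimethylformamide, CN(C)C=O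
Why: Formylation of the lithium acetylide with DMF adds the future C5, and the buffered inverse quench should release the 2‑ynal without conjugate addition of dimethylamine and without loss of the acetal.

Step 5
Reactants: 8 allyl alcohol
Product: 9 allyl methoxymethyl ether
Conditions: MOMCl, iPr2NEt, CH2Cl2, 0 °C to rt
Reagents that add atoms: chloromethyl methyl ether, COCCl
Why: O‑Alkylation of the alcohol with the α‑chloro ether under amine base (Williamson‑type) gives the donor for the γ‑alkoxyallyl reagent.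

Step 6
Reactants: 7 (6S)-8,8-dimethoxy-6-methyloct-2-ynal; 9 allyl methoxymethyl ether
Product: 12 (3S,4S,9S)-11,11-dimethoxy-3-(methoxymethoxy)-9-methylundec-1-en-5-yn-4-ol, via allylborane 10 (not isolated), via borinate 11 (not isolated)
Conditions: 9, s-BuLi, THF, −78 °C; (+)-B-methoxydiisopinocampheylborane; BF3·OEt2; then 7, −78 °C; NaOH, H2O2, 0 °C to rt
Reagents that add atoms: none
Why: Brown alkoxyallylboration: the (Z)‑γ‑alkoxyallylborane reacts through a chair six‑membered transition state, so its Z geometry gives the syn C4/C5 relationship, and the isopinocampheyl groups derived from (−)‑α‑pinene should direct attack to the Re face of the ynal, which sets C5 and C4 together.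

Step 7
Reactants: 12 (3S,4S,9S)-11,11-dimethoxy-3-(methoxymethoxy)-9-methylundec-1-en-5-yn-4-ol
Product: 13 (3S,4R,5E,9S)-11,11-dimethoxy-3-(methoxymethoxy)-9-methyl-5-(tributylstannyl)undeca-1,5-dien-4-ol
Conditions: Bu3SnH, Mo(CO)3(CNtBu)3 (cat.), hydroquinone (cat.), THF, 55 °C
Reagents that add atoms: tributyltin hydride, CCCC[SnH](CCCC)CCCC
Why: Molybdenum‑catalysed syn‑hydrostannation of the propargylic alcohol should place tin on the carbon next to the carbinol (C6) and hydrogen on C7 from the same side, which fixes the C6=C7 geometry with C8 cis to C5 and leaves the isolated vinyl group alone.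

Step 8
Reactants: 13 (3S,4R,5E,9S)-11,11-dimethoxy-3-(methoxymethoxy)-9-methyl-5-(tributylstannyl)undeca-1,5-dien-4-ol
Product: 14 methyl (2E,6S)-2-[(1S,2S)-1-hydroxy-2-(methoxymethoxy)but-3-en-1-yl]-8,8-dimethoxy-6-methyloct-2-enoate
Conditions: CO (1 atm), Pd(OAc)2 (cat.), Ph3As, 1,4-benzoquinone, CF3CO2H (cat.), MeOH, rt
Reagents that add atoms: carbon monoxide, [C-]#[O+]; methanol, CO
Why: Palladium‑catalysed oxidative methoxycarbonylation of the alkenylstannane (Stille‑type transmetalation, CO insertion, methanolysis, benzoquinone as reoxidant) replaces tin by CO2Me with retention of the double‑bond geometry and tolerates the free allylic hydroxyl.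

Step 9
Reactants: 14 methyl (2E,6S)-2-[(1S,2S)-1-hydroxy-2-(methoxymethoxy)but-3-en-1-yl]-8,8-dimethoxy-6-methyloct-2-enoate
Product: 15 methyl (2E,6S)-2-[(1S,2S)-1-[(tert-butyldimethylsilyl)oxy]-2-(methoxymethoxy)but-3-en-1-yl]-8,8-dimethoxy-6-methyloct-2-enoate
Conditions: TBSCl, imidazole, DMAP (cat.), DMF, 40 °C
Reagents that add atoms: tert-butyldimethylsilyl chloride, CC(C)(C)[Si](C)(C)Cl
Why: Imidazole‑promoted silylation protects the C5 hydroxyl so that the two oxygens at C4 and C5 stay distinguishable to the end, under conditions that do not touch the dimethyl acetal.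

Step 10
Reactants: 15 methyl (2E,6S)-2-[(1S,2S)-1-[(tert-butyldimethylsilyl)oxy]-2-(methoxymethoxy)but-3-en-1-yl]-8,8-dimethoxy-6-methyloct-2-enoate
Product: 17 methyl (2E,6S)-2-[(1S,2R)-1-[(tert-butyldimethylsilyl)oxy]-2-(methoxymethoxy)-3-oxopropyl]-8,8-dimethoxy-6-methyloct-2-enoate, via diol 16 (not isolated)
Conditions: OsO4 (cat.), NaIO4, 2,6-lutidine, dioxane–H2O, rt
Reagents that add atoms: OsO4, O=[Os](=O)(=O)=O (oxygen carrier, regenerated by periodate); sodium periodate, [Na+].[O-]I(=O)(=O)=O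
Why: Johnson–Lemieux oxidative cleavage: the electrophilic, sterically sensitive OsO4 should dihydroxylate the monosubstituted vinyl group in preference to the trisubstituted, electron‑poor and hindered enoate, and periodate cleaves the diol to the C3a aldehyde.

Step 11
Reactants: 17 methyl (2E,6S)-2-[(1S,2R)-1-[(tert-butyldimethylsilyl)oxy]-2-(methoxymethoxy)-3-oxopropyl]-8,8-dimethoxy-6-methyloct-2-enoate
Product: 18 methyl (2E,6S)-2-[(1S,2S)-1-[(tert-butyldimethylsilyl)oxy]-2-(methoxymethoxy)but-3-yn-1-yl]-8,8-dimethoxy-6-methyloct-2-enoate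
Conditions: MeC(O)C(N2)P(O)(OMe)2, K2CO3, MeOH, 0 °C to rt
Reagents that add atoms: dimethyl (1-diazo-2-oxopropyl)phosphonate, COP(=O)(OC)C(=[N+]=[N-])C(C)=O
Why: A second Ohira–Bestmann homologation adds the future C3, and the mild carbonate base should neither epimerize the α‑alkoxy aldehyde at C4 nor attack the methyl ester.

Step 12
Reactants: 18 methyl (2E,6S)-2-[(1S,2S)-1-[(tert-butyldimethylsilyl)oxy]-2-(methoxymethoxy)but-3-yn-1-yl]-8,8-dimethoxy-6-methyloct-2-enoate
Product: 20 methyl (2E,6S)-2-[(1S,2S)-1-[(tert-butyldimethylsilyl)oxy]-2-(methoxymethoxy)penta-3,4-dien-1-yl]-8,8-dimethoxy-6-methyloct-2-enoate, via propargylic amine 19 (not isolated)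
Conditions: (CH2O)n, iPr2NH, CuBr, dioxane, reflux
Reagents that add atoms: paraformaldehyde (formaldehyde), C=O
Why: Crabbé homologation: copper‑mediated Mannich reaction of the terminal alkyne with formaldehyde and diisopropylamine, followed by 1,5‑hydride transfer from the amine and loss of the imine, gives the terminal allene, and propargylic ethers are good substrates.

Step 13
Reactants: 20 methyl (2E,6S)-2-[(1S,2S)-1-[(tert-butyldimethylsilyl)oxy]-2-(methoxymethoxy)penta-3,4-dien-1-yl]-8,8-dimethoxy-6-methyloct-2-enoate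
Product: 21 methyl (2E,6S)-2-[(1S,2S)-1-[(tert-butyldimethylsilyl)oxy]-2-(methoxymethoxy)penta-3,4-dien-1-yl]-6-methyl-8-oxooct-2-enoate
Conditions: PPTS, acetone–H2O, 50 °C
Reagents that add atoms: water, O
Why: Acid‑catalysed acetal hydrolysis frees the C11a aldehyde, and the MOM ether, the secondary TBS ether and the allene should tolerate pyridinium tosylate.

Step 14
Reactants: 21 methyl (2E,6S)-2-[(1S,2S)-1-[(tert-butyldimethylsilyl)oxy]-2-(methoxymethoxy)penta-3,4-dien-1-yl]-6-methyl-8-oxooct-2-enoate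
Product: 24 methyl (3aS,4S,5S,6E,10S,11aR)-5-[(tert-butyldimethylsilyl)oxy]-4-(methoxymethoxy)-10-methyl-3-methylidene-2-oxo-2,3,3a,4,5,8,9,10,11,11a-decahydrocyclodeca[b]furan-6-carboxylate, via nickelalactone 22 (not isolated), via hydroxy acid 23 (not isolated)
Conditions: Ni(cod)2 (2 equiv), DBU, CO2 (1 atm), THF, 0 °C, slow addition of 21 (final ca. 2 mM), then rt; aq. HCl work-up
Reagents that add atoms: carbon dioxide, O=C=O
Why: Proposed new method: zerovalent nickel with DBU as ligand should couple CO2 with the terminal allene of 21 by oxidative cyclization, joining the central allene carbon (C3) to CO2 (C2) and giving the five‑membered nickelalactone 22, a 2‑carboxylato‑allylnickel; this allyl nucleophile then adds through its substituted terminus (C3a) to the tethered aldehyde (C11a) in a six‑membered Ni–O transition state, and acid work‑up lactonizes the γ‑hydroxy acid 23 to 24. The closest known reaction type is the nickel‑mediated carboxylation of terminal allenes with CO2 followed by addition of the allylnickel carboxylate to an aldehyde (between separate molecules and for small carbocycles), combined with the chromium‑ or indium‑mediated Barbier closure of 2‑(halomethyl)acrylates onto aldehydes used for ten‑membered germacranolide rings; because both C–C bond formations also run without a tether, ring size should be limited only by dilution. The carbocycle closes 10‑exo‑trig (C3a onto the aldehyde carbon) and the lactone 5‑exo‑trig (O1 onto the carboxyl carbon C2). C3a should be controlled by the C4 stereocenter, with C4–H eclipsing the allyl plane to avoid allylic 1,3‑strain with the CH2–Ni terminus and the aldehyde carbon bonding anti to the C4–C5 bond and gauche to the C4–O bond; C11a should follow from C3a through the cyclic transition state spanned by the ten‑membered ring, which gives the anti adduct and hence the trans‑fused lactone. The step needs CO2 at the central allene carbon (the intrinsic sense of nickelalactone formation), attack through the substituted allyl terminus (nickel rests on the CH2 end and the alternative would need a twelve‑membered ring), reaction of the allene before the trisubstituted enoate (the allene is the better ligand and CO2 is in excess) and no leaving group on the allenyl carbinol oxygen, which is why C4–O is carried as the MOM ether and not as the ester.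

Step 15
Reactants: 24 methyl (3aS,4S,5S,6E,10S,11aR)-5-[(tert-butyldimethylsilyl)oxy]-4-(methoxymethoxy)-10-methyl-3-methylidene-2-oxo-2,3,3a,4,5,8,9,10,11,11a-decahydrocyclodeca[b]furan-6-carboxylate
Product: 26 methyl (3aR,4S,5S,6E,10S,11aR)-5-[(tert-butyldimethylsilyl)oxy]-4-hydroxy-10-methyl-3-methylidene-2-oxo-2,3,3a,4,5,8,9,10,11,11a-decahydrocyclodeca[b]furan-6-carboxylate, via bipyridinium salt 25 (not isolated)
Conditions: Me3SiOTf, 2,2′-bipyridyl, CH2Cl2, 0 °C; then H2O
Reagents that add atoms: none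
Why: Lewis‑acid cleavage of the MOM acetal: the silyl triflate ionizes the acetal, bipyridyl traps the oxocarbenium ion as a pyridinium salt that water hydrolyses, and these buffered conditions should leave the TBS ether, both esters and the α‑methylene lactone (the C3a descriptor changes only through the priority rules).

Step 16
Reactants: 26 methyl (3aR,4S,5S,6E,10S,11aR)-5-[(tert-butyldimethylsilyl)oxy]-4-hydroxy-10-methyl-3-methylidene-2-oxo-2,3,3a,4,5,8,9,10,11,11a-decahydrocyclodeca[b]furan-6-carboxylate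
Product: 27 methyl (3aS,4S,5S,6E,10S,11aR)-5-[(tert-butyldimethylsilyl)oxy]-10-methyl-3-methylidene-4-[(3-methylbutanoyl)oxy]-2-oxo-2,3,3a,4,5,8,9,10,11,11a-decahydrocyclodeca[b]furan-6-carboxylate
Conditions: (iBuCO)2O, DMAP (cat.), Et3N, CH2Cl2, 0 °C to rt
Reagents that add atoms: 3-methylbutanoic anhydride, CC(C)CC(=O)OC(=O)CC(C)C
Why: DMAP‑catalysed acyl transfer to the only free hydroxyl installs the isovalerate at C4 with retention.

Step 17
Reactants: 27 methyl (3aS,4S,5S,6E,10S,11aR)-5-[(tert-butyldimethylsilyl)oxy]-10-methyl-3-methylidene-4-[(3-methylbutanoyl)oxy]-2-oxo-2,3,3a,4,5,8,9,10,11,11a-decahydrocyclodeca[b]furan-6-carboxylate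
Product: 28 methyl (3aS,4S,5S,6E,10S,11aR)-5-hydroxy-10-methyl-3-methylidene-4-[(3-methylbutanoyl)oxy]-2-oxo-2,3,3a,4,5,8,9,10,11,11a-decahydrocyclodeca[b]furan-6-carboxylate (CNP0544142.1)
Conditions: HF·pyridine, pyridine, THF, 0 °C to rt
Reagents that add atoms: none
Why: Fluoride‑mediated desilylation under buffered acidic conditions frees the C5 hydroxyl without base, so the neighbouring isovalerate should not migrate and the α‑methylene lactone should not be attacked.

**Compound list**

1 | (S)-citronellal, (3S)-3,7-dimethyloct-6-enal | O=CC[C@@H](C)CCC=C(C)C | starting material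
2 | (6S)-8,8-dimethoxy-2,6-dimethyloct-2-ene | COC(OC)C[C@@H](C)CCC=C(C)C | intermediate
3 | ozonide, 3-[(3S)-5,5-dimethoxy-3-methylpentyl]-5,5-dimethyl-1,2,4-trioxolane | COC(OC)C[C@@H](C)CCC1OOC(C)(C)O1 | intermediate
4 | (4S)-6,6-dimethoxy-4-methylhexanal | COC(OC)C[C@@H](C)CCC=O | intermediate
5 | (5S)-7,7-dimethoxy-5-methylhept-1-yne | COC(OC)C[C@@H](C)CCC#C | intermediate
6 | lithium acetylide of 5 | COC(OC)C[C@@H](C)CCC#C[Li] | intermediate
7 | (6S)-8,8-dimethoxy-6-methyloct-2-ynal | COC(OC)C[C@@H](C)CCC#CC=O | intermediate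
8 | allyl alcohol, prop-2-en-1-ol | C=CCO | starting material
9 | allyl methoxymethyl ether, 3-(methoxymethoxy)prop-1-ene | C=CCOCOC | intermediate
10 | [(2Z)-3-(methoxymethoxy)prop-2-en-1-yl]bis[(1S,2R,3S,5S)-isopinocampheyl]borane | COCO/C=C\CB([C@H]1C[C@H]2C[C@@H]([C@@H]1C)C2(C)C)[C@H]1C[C@H]2C[C@@H]([C@@H]1C)C2(C)C | intermediate
11 | bis[(1S,2R,3S,5S)-isopinocampheyl]borinate of 12 (boron on the C5 oxygen) | COC(OC)C[C@@H](C)CCC#C[C@H](OB([C@H]1C[C@H]2C[C@@H]([C@@H]1C)C2(C)C)[C@H]1C[C@H]2C[C@@H]([C@@H]1C)C2(C)C)[C@@H](OCOC)C=C | intermediate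
12 | (3S,4S,9S)-11,11-dimethoxy-3-(methoxymethoxy)-9-methylundec-1-en-5-yn-4-ol | COC(OC)C[C@@H](C)CCC#C[C@H](O)[C@@H](OCOC)C=C | intermediate
13 | (3S,4R,5E,9S)-11,11-dimethoxy-3-(methoxymethoxy)-9-methyl-5-(tributylstannyl)undeca-1,5-dien-4-ol | COC(OC)C[C@@H](C)CC/C=C(/[Sn](CCCC)(CCCC)CCCC)[C@H](O)[C@@H](OCOC)C=C | intermediate
14 | methyl (2E,6S)-2-[(1S,2S)-1-hydroxy-2-(methoxymethoxy)but-3-en-1-yl]-8,8-dimethoxy-6-methyloct-2-enoate | COC(OC)C[C@@H](C)CC/C=C(/C(=O)OC)[C@H](O)[C@@H](OCOC)C=C | intermediate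
15 | methyl (2E,6S)-2-[(1S,2S)-1-[(tert-butyldimethylsilyl)oxy]-2-(methoxymethoxy)but-3-en-1-yl]-8,8-dimethoxy-6-methyloct-2-enoate | COC(OC)C[C@@H](C)CC/C=C(/C(=O)OC)[C@H](O[Si](C)(C)C(C)(C)C)[C@@H](OCOC)C=C | intermediate
16 | methyl (2E,6S)-2-[(1S,2S)-1-[(tert-butyldimethylsilyl)oxy]-3,4-dihydroxy-2-(methoxymethoxy)butyl]-8,8-dimethoxy-6-methyloct-2-enoate (both carbinol epimers) | COC(OC)C[C@@H](C)CC/C=C(/C(=O)OC)[C@H](O[Si](C)(C)C(C)(C)C)[C@@H](OCOC)C(O)CO | intermediate
17 | methyl (2E,6S)-2-[(1S,2R)-1-[(tert-butyldimethylsilyl)oxy]-2-(methoxymethoxy)-3-oxopropyl]-8,8-dimethoxy-6-methyloct-2-enoate | COC(OC)C[C@@H](C)CC/C=C(/C(=O)OC)[C@H](O[Si](C)(C)C(C)(C)C)[C@@H](OCOC)C=O | intermediate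
18 | methyl (2E,6S)-2-[(1S,2S)-1-[(tert-butyldimethylsilyl)oxy]-2-(methoxymethoxy)but-3-yn-1-yl]-8,8-dimethoxy-6-methyloct-2-enoate | COC(OC)C[C@@H](C)CC/C=C(/C(=O)OC)[C@H](O[Si](C)(C)C(C)(C)C)[C@@H](OCOC)C#C | intermediate
19 | methyl (2E,6S)-2-[(1S,2S)-1-[(tert-butyldimethylsilyl)oxy]-5-(diisopropylamino)-2-(methoxymethoxy)pent-3-yn-1-yl]-8,8-dimethoxy-6-methyloct-2-enoate | COC(OC)C[C@@H](C)CC/C=C(/C(=O)OC)[C@H](O[Si](C)(C)C(C)(C)C)[C@@H](OCOC)C#CCN(C(C)C)C(C)C | intermediate
20 | methyl (2E,6S)-2-[(1S,2S)-1-[(tert-butyldimethylsilyl)oxy]-2-(methoxymethoxy)penta-3,4-dien-1-yl]-8,8-dimethoxy-6-methyloct-2-enoate | COC(OC)C[C@@H](C)CC/C=C(/C(=O)OC)[C@H](O[Si](C)(C)C(C)(C)C)[C@@H](OCOC)C=C=C | intermediate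
21 | methyl (2E,6S)-2-[(1S,2S)-1-[(tert-butyldimethylsilyl)oxy]-2-(methoxymethoxy)penta-3,4-dien-1-yl]-6-methyl-8-oxooct-2-enoate | O=CC[C@@H](C)CC/C=C(/C(=O)OC)[C@H](O[Si](C)(C)C(C)(C)C)[C@@H](OCOC)C=C=C | intermediate
22 | nickelalactone: 4-alkylidene-1-oxa-2-nickelacyclopentan-5-one from the allene of 21 and CO2 (DBU on nickel not drawn; alkylidene geometry open) | O=CC[C@@H](C)CC/C=C(/C(=O)OC)[C@H](O[Si](C)(C)C(C)(C)C)[C@@H](OCOC)C=C1C[Ni]OC1=O | intermediate
23 | 2-[(1S,2R,4S,7E,9S,10S)-9-[(tert-butyldimethylsilyl)oxy]-2-hydroxy-8-(methoxycarbonyl)-10-(methoxymethoxy)-4-methylcyclodec-7-en-1-yl]prop-2-enoic acid | O[C@@H]1C[C@@H](C)CC/C=C(/C(=O)OC)[C@H](O[Si](C)(C)C(C)(C)C)[C@@H](OCOC)[C@H]1C(=C)C(=O)O | intermediate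
24 | methyl (3aS,4S,5S,6E,10S,11aR)-5-[(tert-butyldimethylsilyl)oxy]-4-(methoxymethoxy)-10-methyl-3-methylidene-2-oxo-2,3,3a,4,5,8,9,10,11,11a-decahydrocyclodeca[b]furan-6-carboxylate | C=C1C(=O)O[C@@H]2C[C@@H](C)CC/C=C(/C(=O)OC)[C@H](O[Si](C)(C)C(C)(C)C)[C@@H](OCOC)[C@@H]12 | intermediate
25 | N-(alkoxymethyl)-2,2′-bipyridinium triflate of 26 (on the C4 oxygen) | C=C1C(=O)O[C@@H]2C[C@@H](C)CC/C=C(/C(=O)OC)[C@H](O[Si](C)(C)C(C)(C)C)[C@@H](OC[n+]3ccccc3-c3ccccn3)[C@@H]12.[O-]S(=O)(=O)C(F)(F)F | intermediate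
26 | methyl (3aR,4S,5S,6E,10S,11aR)-5-[(tert-butyldimethylsilyl)oxy]-4-hydroxy-10-methyl-3-methylidene-2-oxo-2,3,3a,4,5,8,9,10,11,11a-decahydrocyclodeca[b]furan-6-carboxylate | C=C1C(=O)O[C@@H]2C[C@@H](C)CC/C=C(/C(=O)OC)[C@H](O[Si](C)(C)C(C)(C)C)[C@@H](O)[C@@H]12 | intermediate
27 | methyl (3aS,4S,5S,6E,10S,11aR)-5-[(tert-butyldimethylsilyl)oxy]-10-methyl-3-methylidene-4-[(3-methylbutanoyl)oxy]-2-oxo-2,3,3a,4,5,8,9,10,11,11a-decahydrocyclodeca[b]furan-6-carboxylate | C=C1C(=O)O[C@@H]2C[C@@H](C)CC/C=C(/C(=O)OC)[C@H](O[Si](C)(C)C(C)(C)C)[C@@H](OC(=O)CC(C)C)[C@@H]12 | intermediate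
28 | methyl (3aS,4S,5S,6E,10S,11aR)-5-hydroxy-10-methyl-3-methylidene-4-[(3-methylbutanoyl)oxy]-2-oxo-2,3,3a,4,5,8,9,10,11,11a-decahydrocyclodeca[b]furan-6-carboxylate | C=C1C(=O)O[C@@H]2C[C@@H](C)CC/C=C(/C(=O)OC)[C@H](O)[C@@H](OC(=O)CC(C)C)[C@@H]12 | target

**Step count and risks**

Total steps: 17 (16 in the main line and 1 for the allyl ether 9). Longest linear sequence: 16 steps (steps 1–4 and 6–17).

Steps most likely to fail:

1. Step 14 (proposed new method). What may go wrong: oligomerization in place of ring closure; β‑elimination of the C4 alkoxy group from the allylnickel; addition through the unsubstituted allyl terminus; engagement of the enoate by nickel; or poor facial selectivity at C3a. Fallback with known chemistry, setting out from aldehyde 17 and returning at lactone 24: a Morita–Baylis–Hillman reaction of 17 with methyl acrylate (DABCO) should give the hydroxy ester F1; NBS and Me2S should convert it by SN2′ displacement into the (Z)-2-(bromomethyl)enoate F2; PPTS in wet acetone frees the bromo aldehyde F3; CrCl2 (divalent chromium) in THF at high dilution then closes the ten‑membered ring by an intramolecular Nozaki–Hiyama/Barbier allylation of the kind used for germacranolides, and acid‑induced lactonization onto the neighbouring ester gives 24. In this variant C2–C3 is in place before the ring closes and only C3a–C11a forms in the macrocyclization.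

2. Step 7. What may go wrong: loss of regiocontrol, with tin delivered to C7 instead of C6. Fallback setting out from 12 and returning at 13: MnO2 oxidation gives the ynone F4; palladium‑catalysed hydrostannation (Bu3SnH, Pd(PPh3)4) places tin α to the carbonyl by syn addition and gives the stannyl enone F5; a Corey–Bakshi–Shibata 1,2‑reduction, with the catalyst enantiomer chosen for the C5 configuration (the Felkin sense of the α‑alkoxy ketone points the same way), returns 13.

3. Step 10. What may go wrong: loss of chemoselectivity through competing dihydroxylation of the enoate C6=C7 bond. Fallback setting out from 13 and returning at 17, in which the enoate is made only after the cleavage: iododestannylation with I2 gives the alkenyl iodide F6 with retention; TBSCl and imidazole give the silyl ether F7; OsO4 and NaIO4 cleave the vinyl group, now the only alkene that OsO4 attacks readily, to the iodo aldehyde F8; palladium‑catalysed methoxycarbonylation (Pd(PPh3)4, CO, MeOH, Et3N) then gives 17.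

Further compounds
F1 | step 14 | methyl (2E,6S)-2-[(1S,2S)-1-[(tert-butyldimethylsilyl)oxy]-3-hydroxy-4-(methoxycarbonyl)-2-(methoxymethoxy)pent-4-en-1-yl]-8,8-dimethoxy-6-methyloct-2-enoate (both carbinol epimers) | COC(OC)C[C@@H](C)CC/C=C(/C(=O)OC)[C@H](O[Si](C)(C)C(C)(C)C)[C@@H](OCOC)C(O)C(=C)C(=O)OC
F2 | step 14 | methyl (2E,6S)-2-[(1S,2S,3Z)-5-bromo-1-[(tert-butyldimethylsilyl)oxy]-4-(methoxycarbonyl)-2-(methoxymethoxy)pent-3-en-1-yl]-8,8-dimethoxy-6-methyloct-2-enoate | COC(OC)C[C@@H](C)CC/C=C(/C(=O)OC)[C@H](O[Si](C)(C)C(C)(C)C)[C@@H](OCOC)/C=C(/C(=O)OC)CBr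
F3 | step 14 | methyl (2E,6S)-2-[(1S,2S,3Z)-5-bromo-1-[(tert-butyldimethylsilyl)oxy]-4-(methoxycarbonyl)-2-(methoxymethoxy)pent-3-en-1-yl]-6-methyl-8-oxooct-2-enoate | O=CC[C@@H](C)CC/C=C(/C(=O)OC)[C@H](O[Si](C)(C)C(C)(C)C)[C@@H](OCOC)/C=C(/C(=O)OC)CBr
F4 | step 7 | (3S,9S)-11,11-dimethoxy-3-(methoxymethoxy)-9-methylundec-1-en-5-yn-4-one | COC(OC)C[C@@H](C)CCC#CC(=O)[C@@H](OCOC)C=C
F5 | step 7 | (3S,5E,9S)-11,11-dimethoxy-3-(methoxymethoxy)-9-methyl-5-(tributylstannyl)undeca-1,5-dien-4-one | COC(OC)C[C@@H](C)CC/C=C(/[Sn](CCCC)(CCCC)CCCC)C(=O)[C@@H](OCOC)C=C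
F6 | step 10 | (3S,4R,5E,9S)-5-iodo-11,11-dimethoxy-3-(methoxymethoxy)-9-methylundeca-1,5-dien-4-ol | COC(OC)C[C@@H](C)CC/C=C(/I)[C@H](O)[C@@H](OCOC)C=C
F7 | step 10 | tert-butyldimethylsilyl ether of F6 (on the C5 oxygen) | COC(OC)C[C@@H](C)CC/C=C(/I)[C@H](O[Si](C)(C)C(C)(C)C)[C@@H](OCOC)C=C
F8 | step 10 | (2R,3R,4E,8S)-3-[(tert-butyldimethylsilyl)oxy]-4-iodo-10,10-dimethoxy-2-(methoxymethoxy)-8-methyldec-4-enal | COC(OC)C[C@@H](C)CC/C=C(/I)[C@H](O[Si](C)(C)C(C)(C)C)[C@@H](OCOC)C=O
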